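Numbering used: 1,2-dioxolane O1–O2–C3–C4–C5 (C3 carries CH3 and the CH2CO2H arm, C5 carries CH3 and the chain, O1 is on C5); chain C6H2–C7H(CH3)–C8…C11–C12=C13–C14–C15–C16=C17–Ph.
Retrosynthetic cuts: CO2H back to CH2OH (arm carried as CH2CH2OTBDPS, TBDPS = tert-butyldiphenylsilyl); C12=C13 (Julia–Kocienski); the dioxolane at C3–C4 and O1–C5 in one [3+2] annulation of a methyl-ketone silylperoxy ketal with a 2-methyl-1-alkene; C8–C9 (copper-catalysed tosylate/Grignard coupling); C6–C7 (Evans alkylation).
Enabling feature: in the dioxolane the peroxide-bearing C3 is at ketone oxidation level (a latent peroxycarbenium ion) and C4H2–C5(CH3) is a latent 1,1-disubstituted alkene whose Markovnikov cation is the tertiary C5; O1 belongs to the same peroxide, so it closes the ring on C5 once C3–C4 is made.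
Forward order: peroxy ketal 5 (steps 1–3) and diene 13 (steps 4–7) are united to the only ring, dioxolane 16 (step 8); the vinyl end becomes the C12 aldehyde (step 9), sulfone 27 (steps 10–13) adds C13–C17–Ph (step 14), then desilylation and oxidation of the arm (steps 15 and 16).
Stereochemistry: C7 from the Evans alkylation; C3 and C5 from the chiral counter-anion in the annulation (C7 makes all stereoisomers diastereomers); E-C16=C17 from the Johnson–Claisen rearrangement; E-C12=C13 from the Julia–Kocienski olefination.
Key step: step 8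

Assumption: the sense of induction of the chiral acid in step 8 cannot be predicted, so the antipode that favours 16 is to be fixed by experiment; pent-4-en-1-ylmagnesium bromide is taken as a purchased THF solution.

Step 1
Reactants: 1 3-methylbut-3-en-1-ol
Product: 2 tert-butyl[(3-methylbut-3-en-1-yl)oxy]diphenylsilane
Conditions: TBDPSCl, imidazole, CH2Cl2, 0 °C to rt
Reagents that add atoms: tert-butyl(chloro)diphenylsilane, CC(C)(C)[Si](Cl)(c1ccccc1)c1ccccc1
Why: Standard silylation of a primary alcohol; the bulky, acid-stable and weakly nucleophilic TBDPS ether is chosen to survive the acidic annulation and to keep the arm below the β-peroxy carbonyl oxidation level until the end.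

Step 2
Reactants: 2 tert-butyl[(3-methylbut-3-en-1-yl)oxy]diphenylsilane
Product: 4 tert-butyl(3-hydroperoxy-3-methoxybutoxy)diphenylsilane (racemic), via carbonyl oxide 3 (not isolated)
Conditions: O3, CH2Cl2/MeOH, NaHCO3, −78 °C; N2 purge, then 0 °C
Reagents that add atoms: ozone, [O-][O+]=O; methanol, CO
Why: Ozonolysis in methanol (Criegee cleavage): the primary ozonide of the 1,1-disubstituted alkene is expected to fragment mainly to formaldehyde and the more substituted ketone O-oxide 3, which methanol traps as the α-methoxy hydroperoxide; the new ketal centre is racemic and is planarised later.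

Step 3
Reactants: 4 tert-butyl(3-hydroperoxy-3-methoxybutoxy)diphenylsilane
Product: 5 tert-butyl{3-methoxy-3-[(triethylsilyl)peroxy]butoxy}diphenylsilane (racemic)
Conditions: Et3SiCl, imidazole, DMAP (4-(dimethylamino)pyridine, cat.), CH2Cl2, 0 °C
Reagents that add atoms: chlorotriethylsilane, CC[Si](Cl)(CC)CC
Why: O-silylation of the hydroperoxide under mild basic conditions that spare the acid-labile peroxy ketal; the Et3Si group later acts as the leaving group on oxygen in the ring closure.

Step 4
Reactants: 6 (R)-4-benzyl-3-propanoyl-1,3-oxazolidin-2-one; 7 3-bromo-2-methylprop-1-ene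
Product: 9 (R)-4-benzyl-3-[(S)-2,4-dimethylpent-4-enoyl]-1,3-oxazolidin-2-one, via sodium enolate 8 (not isolated)
Conditions: NaN(SiMe3)2, THF, −78 °C; then 7, −78 to −40 °C
Reagents that add atoms: none
Why: Evans asymmetric alkylation: the chelated (Z)-enolate 8 is alkylated by the allylic bromide on the face opposite the benzyl group of the (R)-auxiliary, which sets the (S)-α-methyl centre (the later C7).

Step 5
Reactants: 9 (R)-4-benzyl-3-[(S)-2,4-dimethylpent-4-enoyl]-1,3-oxazolidin-2-one
Product: 10 (S)-2,4-dimethylpent-4-en-1-ol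
Conditions: LiBH4, MeOH (1 equiv), THF, 0 °C
Reagents that add atoms: none
Why: Reductive removal of the auxiliary (hydride attack on the exocyclic imide carbonyl) without epimerisation; the 1,1-disubstituted alkene is inert.

Step 6
Reactants: 10 (S)-2,4-dimethylpent-4-en-1-ol
Product: 11 (S)-2,4-dimethylpent-4-en-1-yl 4-methylbenzenesulfonate
Conditions: TsCl, pyridine, CH2Cl2, 0 °C to rt
Reagents that add atoms: 4-methylbenzenesulfonyl chloride, Cc1ccc(cc1)S(Cl)(=O)=O
Why: Sulfonylation of the primary alcohol; the stereocentre is not involved.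

Step 7
Reactants: 11 (S)-2,4-dimethylpent-4-en-1-yl 4-methylbenzenesulfonate; 12 pent-4-en-1-ylmagnesium bromide
Product: 13 (R)-2,4-dimethyldeca-1,9-diene
Conditions: Li2CuCl4 (cat.), THF, −78 °C to rt
Reagents that add atoms: none
Why: Copper-catalysed sp3–sp3 cross-coupling of a primary tosylate with a primary alkyl Grignard reagent; substitution occurs at CH2, so the adjacent stereocentre is untouched (the descriptor changes to R only through the priority rules).

Step 8
Reactants: 5 tert-butyl{3-methoxy-3-[(triethylsilyl)peroxy]butoxy}diphenylsilane; 13 (R)-2,4-dimethyldeca-1,9-diene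
Product: 16 (3S,5R)-3-{2-[tert-butyl(diphenyl)silyl]oxyethyl}-3,5-dimethyl-5-[(2R)-2-methyloct-7-en-1-yl]-1,2-dioxolane, via peroxycarbenium ion 14 (not isolated), via tertiary carbocation 15 (not isolated)
Conditions: enantiopure imidodiphosphorimidate (IDPi) acid [3,3'-Ar2-1,1'-binaphthalene-2,2'-diyl-O2P(=NSO2CF3)]2NH, Ar = 3,5-(CF3)2C6H3 (5 mol %, antipode selected to favour 16), CH2Cl2, −78 °C
Reagents that add atoms: none
Why: Proposed new method: the chiral acid ionises the methoxy group of 5 to peroxycarbenium ion 14, held as an ion pair with the confined chiral anion; the CH2 terminus of the 1,1-disubstituted alkene of 13 adds to its carbenium carbon (C3–C4 bond) to give tertiary cation 15, whose C5 is captured by the distal, silylated peroxide oxygen (O1–C5 bond), the Et3Si group passing to the anion and then to the liberated methanol, which regenerates the acid. The closest known reaction types are the stoichiometric SnCl4-promoted [3+2] annulation of triethylsilylperoxy ketals with alkenes and, for the induction, anion-directed asymmetric catalysis of oxocarbenium–alkene (Prins-type) reactions by confined imidodiphosphorimidate acids; a catalytic enantioselective peroxycarbenium annulation is the unprecedented part. The 1,2-dioxolane, the only ring formed, closes in a stepwise polar [3+2] mode by oxygen capture of a free tertiary cation (formally 5-endo with respect to the former C4=C5 bond, which is no obstacle for a cation). C3 is set in the C–C bond-forming event by discrimination of the two faces of 14 (CH3 versus silyloxyethyl) by the chiral anion, and C5 by the alkene face presented in the same ion pair, ring closure being expected to outrun rotation about C4–C5; the remote (R)-centre of 13 is a bystander. The step needs chemoselectivity for the 1,1-disubstituted over the terminal vinyl double bond, which the substrate secures because only the former leads to a tertiary cation, and regiochemistry, secured by Markovnikov addition; the cis relation of the two large arms and the absolute sense are not biased by the substrate and rest on the catalyst alone. Because the side-chain centre is fixed, every stereoisomeric by-product is a diastereomer of 16 and can be removed, so that 16 should be obtained as a single enantiomer.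

Step 9
Reactants: 16 (3S,5R)-3-{2-[tert-butyl(diphenyl)silyl]oxyethyl}-3,5-dimethyl-5-[(2R)-2-methyloct-7-en-1-yl]-1,2-dioxolane
Product: 18 (6R)-7-[(3R,5S)-5-{2-[tert-butyl(diphenyl)silyl]oxyethyl}-3,5-dimethyl-1,2-dioxolan-3-yl]-6-methylheptanal, via methoxy hydroperoxide 17 (not isolated)
Conditions: O3, CH2Cl2/MeOH, NaHCO3, −78 °C; then Me2S, −78 °C to rt
Reagents that add atoms: ozone, [O-][O+]=O
Why: Ozonolysis of the only remaining C=C with reductive work-up; the fully substituted dialkyl peroxide has no O–H or α-C–H and should be inert to ozone and to Me2S, whereas hydroperoxide 17 is reduced to the aldehyde.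

Step 10
Reactants: 19 1-phenylprop-2-en-1-ol (racemic); 20 1,1,1-triethoxyethane
Product: 22 ethyl (E)-5-phenylpent-4-enoate, via ketene acetal 21 (not isolated)
Conditions: EtCO2H (cat.), neat 20, 140 °C, EtOH distilled off
Reagents that add atoms: none
Why: Johnson–Claisen rearrangement: the [3,3]-sigmatropic shift of ketene acetal 21 through a chair with phenyl equatorial should give the (E)-styrenyl γ,δ-unsaturated ester (C16=C17 geometry).

Step 11
Reactants: 22 ethyl (E)-5-phenylpent-4-enoate
Product: 23 (E)-5-phenylpent-4-en-1-ol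
Conditions: LiAlH4, THF, 0 °C
Reagents that add atoms: none
Why: Hydride reduction of the ester; the isolated styrenyl double bond is not reduced.

Step 12
Reactants: 23 (E)-5-phenylpent-4-en-1-ol; 24 1-phenyl-1H-tetrazole-5-thiol
Product: 25 1-phenyl-5-{[(E)-5-phenylpent-4-en-1-yl]sulfanyl}-1H-tetrazole
Conditions: PPh3, iPrO2CN=NCO2iPr (DIAD), THF, 0 °C to rt
Reagents that add atoms: none
Why: Mitsunobu thioetherification of the primary alcohol with the acidic heteroaryl thiol.

Step 13
Reactants: 25 1-phenyl-5-{[(E)-5-phenylpent-4-en-1-yl]sulfanyl}-1H-tetrazole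
Product: 27 1-phenyl-5-{[(E)-5-phenylpent-4-en-1-yl]sulfonyl}-1H-tetrazole, via sulfoxide 26 (not isolated)
Conditions: (NH4)6Mo7O24·4H2O (cat.), 30% aq H2O2, EtOH, 0 °C to rt
Reagents that add atoms: hydrogen peroxide, OO
Why: Molybdate-catalysed oxidation of sulfide to sulfone through sulfoxide 26; peroxomolybdate oxidises sulfur much faster than the styrenyl double bond.

Step 14
Reactants: 27 1-phenyl-5-{[(E)-5-phenylpent-4-en-1-yl]sulfonyl}-1H-tetrazole; 18 (6R)-7-[(3R,5S)-5-{2-[tert-butyl(diphenyl)silyl]oxyethyl}-3,5-dimethyl-1,2-dioxolan-3-yl]-6-methylheptanal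
Product: 29 tert-butyl{2-[(3S,5R)-3,5-dimethyl-5-((2R,7E,11E)-2-methyl-12-phenyldodeca-7,11-dien-1-yl)-1,2-dioxolan-3-yl]ethoxy}diphenylsilane, via potassium sulfonyl carbanion 28 (not isolated)
Conditions: KN(SiMe3)2, DME (1,2-dimethoxyethane), −60 °C; then 18, −60 °C to rt
Reagents that add atoms: none
Why: Julia–Kocienski olefination: addition of carbanion 28 to the aldehyde, Smiles rearrangement and anti-elimination of SO2 and tetrazololate should give the (E)-C12=C13 alkene (potassium in DME favours the open, anti-selective addition); the dioxolane has no α-C–H (no Kornblum–DeLaMare path) and no acidic C–H, so it should tolerate the base.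

Step 15
Reactants: 29 tert-butyl{2-[(3S,5R)-3,5-dimethyl-5-((2R,7E,11E)-2-methyl-12-phenyldodeca-7,11-dien-1-yl)-1,2-dioxolan-3-yl]ethoxy}diphenylsilane
Product: 30 2-[(3S,5R)-3,5-dimethyl-5-((2R,7E,11E)-2-methyl-12-phenyldodeca-7,11-dien-1-yl)-1,2-dioxolan-3-yl]ethan-1-ol
Conditions: Bu4NF, THF, 0 °C to rt
Reagents that add atoms: none
Why: Fluoride-mediated cleavage of the silyl ether; dialkyl peroxides and the diene are inert to fluoride.

Step 16
Reactants: 30 2-[(3S,5R)-3,5-dimethyl-5-((2R,7E,11E)-2-methyl-12-phenyldodeca-7,11-dien-1-yl)-1,2-dioxolan-3-yl]ethan-1-ol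
Product: 32 2-[(3R,5R)-3,5-dimethyl-5-((2R,7E,11E)-2-methyl-12-phenyldodeca-7,11-dien-1-yl)-1,2-dioxolan-3-yl]acetic acid (CNP0204107.4), via aldehyde 31 (not isolated)
Conditions: TEMPO (2,2,6,6-tetramethylpiperidin-1-oxyl, cat.), PhI(OAc)2, MeCN/H2O, rt
Reagents that add atoms: water, O
Why: Oxoammonium-mediated oxidation of the primary alcohol to aldehyde 31 and, through its hydrate, to the acid under near-neutral conditions that should spare the peroxide and both alkenes and avoid base-induced β-elimination of the β-peroxy carbonyl (the C3 descriptor changes from S to R only through the priority rules).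

Compound list
1 | 3-methylbut-3-en-1-ol | C=C(C)CCO | starting material
2 | tert-butyl[(3-methylbut-3-en-1-yl)oxy]diphenylsilane | C=C(C)CCO[Si](c1ccccc1)(c1ccccc1)C(C)(C)C | intermediate
3 | carbonyl oxide, 4-[tert-butyl(diphenyl)silyl]oxybutan-2-one O-oxide | CC(CCO[Si](c1ccccc1)(c1ccccc1)C(C)(C)C)=[O+][O-] | intermediate
4 | tert-butyl(3-hydroperoxy-3-methoxybutoxy)diphenylsilane (racemic) | COC(C)(CCO[Si](c1ccccc1)(c1ccccc1)C(C)(C)C)OO | intermediate
5 | tert-butyl{3-methoxy-3-[(triethylsilyl)peroxy]butoxy}diphenylsilane (racemic) | COC(C)(CCO[Si](c1ccccc1)(c1ccccc1)C(C)(C)C)OO[Si](CC)(CC)CC | intermediate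
6 | (R)-4-benzyl-3-propanoyl-1,3-oxazolidin-2-one | CCC(=O)N1[C@H](Cc2ccccc2)COC1=O | starting material
7 | 3-bromo-2-methylprop-1-ene | C=C(C)CBr | starting material
8 | sodium (Z)-enolate of 6 | C/C=C(\[O-])N1[C@H](Cc2ccccc2)COC1=O.[Na+] | intermediate
9 | (R)-4-benzyl-3-[(S)-2,4-dimethylpent-4-enoyl]-1,3-oxazolidin-2-one | C=C(C)C[C@H](C)C(=O)N1[C@H](Cc2ccccc2)COC1=O | intermediate
10 | (S)-2,4-dimethylpent-4-en-1-ol | C=C(C)C[C@H](C)CO | intermediate
11 | (S)-2,4-dimethylpent-4-en-1-yl 4-methylbenzenesulfonate | C=C(C)C[C@H](C)COS(=O)(=O)c1ccc(C)cc1 | intermediate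
12 | pent-4-en-1-ylmagnesium bromide | C=CCCC[Mg]Br | starting material
13 | (R)-2,4-dimethyldeca-1,9-diene | C=C(C)C[C@H](C)CCCCC=C | intermediate
14 | peroxycarbenium ion from 5 (loss of methoxide; ion pair with the chiral anion) | CC(CCO[Si](c1ccccc1)(c1ccccc1)C(C)(C)C)=[O+]O[Si](CC)(CC)CC | intermediate
15 | tertiary carbocation at C5 after C3–C4 bond formation (C3 and C7 configured as in 16) | C[C@H](CCCCC=C)C[C+](C)C[C@](C)(CCO[Si](c1ccccc1)(c1ccccc1)C(C)(C)C)OO[Si](CC)(CC)CC | intermediate
16 | (3S,5R)-3-{2-[tert-butyl(diphenyl)silyl]oxyethyl}-3,5-dimethyl-5-[(2R)-2-methyloct-7-en-1-yl]-1,2-dioxolane | C[C@H](CCCCC=C)C[C@]1(C)C[C@](C)(CCO[Si](c2ccccc2)(c2ccccc2)C(C)(C)C)OO1 | intermediate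
17 | chain-end 1-methoxyalkyl hydroperoxide from 16 (vinyl replaced by CH(OMe)OOH, epimers at that carbon) | C[C@H](CCCCC(OC)OO)C[C@]1(C)C[C@](C)(CCO[Si](c2ccccc2)(c2ccccc2)C(C)(C)C)OO1 | intermediate
18 | (6R)-7-[(3R,5S)-5-{2-[tert-butyl(diphenyl)silyl]oxyethyl}-3,5-dimethyl-1,2-dioxolan-3-yl]-6-methylheptanal | C[C@H](CCCCC=O)C[C@]1(C)C[C@](C)(CCO[Si](c2ccccc2)(c2ccccc2)C(C)(C)C)OO1 | intermediate
19 | 1-phenylprop-2-en-1-ol (racemic) | C=CC(O)c1ccccc1 | starting material
20 | 1,1,1-triethoxyethane (triethyl orthoacetate) | CCOC(C)(OCC)OCC | starting material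
21 | ketene acetal, 1-ethoxy-1-[(1-phenylprop-2-en-1-yl)oxy]ethene | C=CC(OC(=C)OCC)c1ccccc1 | intermediate
22 | ethyl (E)-5-phenylpent-4-enoate | CCOC(=O)CC/C=C/c1ccccc1 | intermediate
23 | (E)-5-phenylpent-4-en-1-ol | OCCC/C=C/c1ccccc1 | intermediate
24 | 1-phenyl-1H-tetrazole-5-thiol | Sc1nnnn1-c1ccccc1 | starting material
25 | 1-phenyl-5-{[(E)-5-phenylpent-4-en-1-yl]sulfanyl}-1H-tetrazole | C(CC/C=C/c1ccccc1)Sc1nnnn1-c1ccccc1 | intermediate
26 | 1-phenyl-5-{[(E)-5-phenylpent-4-en-1-yl]sulfinyl}-1H-tetrazole (racemic at sulfur) | O=S(CCC/C=C/c1ccccc1)c1nnnn1-c1ccccc1 | intermediate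
27 | 1-phenyl-5-{[(E)-5-phenylpent-4-en-1-yl]sulfonyl}-1H-tetrazole | O=S(=O)(CCC/C=C/c1ccccc1)c1nnnn1-c1ccccc1 | intermediate
28 | potassium salt of 27 metalated at the carbon next to sulfur | [K+].[CH-](CC/C=C/c1ccccc1)S(=O)(=O)c1nnnn1-c1ccccc1 | intermediate
29 | tert-butyl{2-[(3S,5R)-3,5-dimethyl-5-((2R,7E,11E)-2-methyl-12-phenyldodeca-7,11-dien-1-yl)-1,2-dioxolan-3-yl]ethoxy}diphenylsilane | C[C@H](CCCC/C=C/CC/C=C/c1ccccc1)C[C@]1(C)C[C@](C)(CCO[Si](c2ccccc2)(c2ccccc2)C(C)(C)C)OO1 | intermediate
30 | 2-[(3S,5R)-3,5-dimethyl-5-((2R,7E,11E)-2-methyl-12-phenyldodeca-7,11-dien-1-yl)-1,2-dioxolan-3-yl]ethan-1-ol | C[C@H](CCCC/C=C/CC/C=C/c1ccccc1)C[C@]1(C)C[C@](C)(CCO)OO1 | intermediate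
31 | 2-[(3R,5R)-3,5-dimethyl-5-((2R,7E,11E)-2-methyl-12-phenyldodeca-7,11-dien-1-yl)-1,2-dioxolan-3-yl]acetaldehyde | C[C@H](CCCC/C=C/CC/C=C/c1ccccc1)C[C@]1(C)C[C@](C)(CC=O)OO1 | intermediate
32 | 2-[(3R,5R)-3,5-dimethyl-5-((2R,7E,11E)-2-methyl-12-phenyldodeca-7,11-dien-1-yl)-1,2-dioxolan-3-yl]acetic acid (CNP0204107.4) | C[C@H](CCCC/C=C/CC/C=C/c1ccccc1)C[C@]1(C)C[C@](C)(CC(=O)O)OO1 | target

Total step count: 16. Longest linear sequence: 9 steps (steps 4, 5, 6, 7, 8, 9, 14, 15, 16, from imide 6).

Steps most likely to fail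

Step 8 (proposed new method). What may go wrong:
- weak facial discrimination in the ion pair;
- proton loss from cation 15 to homoallylic peroxides;
- capture of 15 by the arm ether oxygen (six-membered), which the bulky TBDPS group is meant to suppress;
- acid-induced rearrangement of the peroxide.

Fallback with known chemistry and no catalyst control: setting out from 5 and 13, the established stoichiometric annulation with SnCl4 (CH2Cl2, −78 °C) should form the same two bonds without asymmetric induction. It would give 16 together with its ring diastereomers: the isomer with both ring centres inverted F1, the C3 epimer F2 and the C5 epimer F3. The approach to stereochemistry then changes from catalyst control to separation. The fixed (R)-centre at C7 acts as an internal resolving element, so the four products are diastereomers and 16 is isolated by preparative HPLC, if necessary after desilylation at the alcohol stage. The route is rejoined at 16.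

Step 14. What may go wrong: erosion of E selectivity in the addition/Smiles sequence and base-induced self-condensation of the enolisable aldehyde 18. Fallback: setting out from 16 (steps 9 and 14 are then skipped), cross-metathesis of its terminal vinyl group with an excess of (E)-hexa-1,5-dien-1-ylbenzene F4, to be made from cinnamyl bromide and allylmagnesium bromide in THF. With the second-generation Grubbs catalyst RuCl2(=CHPh)(PCy3)(H2IMes) in CH2Cl2 at 40 °C this should give 29 directly. Dialkyl peroxides are compatible with ruthenium carbene catalysts, the thermodynamically preferred E isomer should dominate, and residual Z isomer would be removed on AgNO3-impregnated silica. The route is rejoined at 29.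

Step 2. What may go wrong: fragmentation of the primary ozonide in the unwanted direction (ketone plus formaldehyde O-oxide) and decomposition of the labile hydroperoxy ketal on isolation. Fallback: setting out from 2, ozonolysis in CH2Cl2 at −78 °C gives the ozonide 3-{2-[tert-butyl(diphenyl)silyl]oxyethyl}-3-methyl-1,2,4-trioxolane F5. Reduction with PPh3 should give 4-[tert-butyl(diphenyl)silyl]oxybutan-2-one F6, whatever the direction of fragmentation. Ketalisation (HC(OMe)3, MeOH, cat. TsOH) gives tert-butyl(3,3-dimethoxybutoxy)diphenylsilane F7. Acid-catalysed exchange with anhydrous ethereal H2O2 (cat. camphorsulfonic acid, 0 °C), the known perhydrolysis of ketals, should then deliver 4, where the route is rejoined.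

Further compounds
F1 | step 8 | diastereomer of 16 with both ring centres inverted (3R,5S; arms cis) | C[C@H](CCCCC=C)C[C@@]1(C)C[C@@](C)(CCO[Si](c2ccccc2)(c2ccccc2)C(C)(C)C)OO1
F2 | step 8 | C3 epimer of 16 (3R,5R; arms trans) | C[C@H](CCCCC=C)C[C@]1(C)C[C@@](C)(CCO[Si](c2ccccc2)(c2ccccc2)C(C)(C)C)OO1
F3 | step 8 | C5 epimer of 16 (3S,5S; arms trans) | C[C@H](CCCCC=C)C[C@@]1(C)C[C@](C)(CCO[Si](c2ccccc2)(c2ccccc2)C(C)(C)C)OO1
F4 | step 14 | (E)-hexa-1,5-dien-1-ylbenzene | C=CCC/C=C/c1ccccc1
F5 | step 2 | 3-{2-[tert-butyl(diphenyl)silyl]oxyethyl}-3-methyl-1,2,4-trioxolane | CC1(CCO[Si](c2ccccc2)(c2ccccc2)C(C)(C)C)OCOO1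
F6 | step 2 | 4-[tert-butyl(diphenyl)silyl]oxybutan-2-one | CC(=O)CCO[Si](c1ccccc1)(c1ccccc1)C(C)(C)C
F7 | step 2 | tert-butyl(3,3-dimethoxybutoxy)diphenylsilane | COC(C)(CCO[Si](c1ccccc1)(c1ccccc1)C(C)(C)C)OC
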